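**Retrosynthetic overview**

1. Rings: A = hydroxylated ring with its ether O para to OH; B = para-phenylene; C = hydroxylated ring with its ether O ortho to OH; D = meta-phenylene. The macrocycle is the 18-membered ring A–CH2CH2–B–O–C–CH2CH2–D–O.
2. Enabling feature: the ether carbon of ring A (bonded to the O that leads to ring D) is para to the C–OH carbon of ring A, and the ether carbon of ring C (bonded to the O that leads to ring B) is ortho to the C–OH carbon of ring C. Each OH is therefore carried as a formyl group, which activates a C–F bond at that ether carbon for SNAr and becomes OH at the end (double Dakin-type Baeyer–Villiger oxidation).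
3. Disconnections: (i) O(ring D)–C(ring A) by macrocyclising SNAr, the last ring closure; (ii) O(ring B)–C(ring C) by intermolecular SNAr; (iii) both ArCH2–CH2Ar bonds by styrene hydroboration/B-alkyl Suzuki coupling.
4. Ring order: the four benzene rings are bought and no ring is built before the macrocycle. The ring-A formyl group stays a dioxolane (SNAr-silent) while the first ether is made, then is switched on together with the ring-D phenol.
5. The two C–O bonds are those of the presumed biosynthetic phenol couplings (ortho/para to OH), made here with reversed polarity.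

Key step: step 5

Remark: the target has no stereocentre and its 18-membered ring is assumed to be conformationally mobile, so there is no enantiomer to control. Compounds 1, 2, 6 and 8 are taken as catalogue chemicals.

**Step 1**
Reactants: 1 4-ethenylphenyl acetate (4-acetoxystyrene); 2 2-(3-bromo-4-fluorophenyl)-1,3-dioxolane
Product: 5 4-{2-[5-(1,3-dioxolan-2-yl)-2-fluorophenyl]ethyl}phenol, via 9-[2-(4-acetoxyphenyl)ethyl]-9-borabicyclo[3.3.1]nonane 3 (not isolated), via 4-{2-[5-(1,3-dioxolan-2-yl)-2-fluorophenyl]ethyl}phenyl acetate 4 (not isolated)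
Conditions: 1 (1.3 equiv), 9-BBN (1.25 equiv), THF, 0 °C to rt; then 2 (1.0 equiv), PdCl2(dppf) (3 mol %), K3PO4·H2O (3 equiv), DMF, 50 °C; then MeOH, K2CO3 (cat.), rt, same flask; NH4Cl work-up
Reagents that add atoms: 9-BBN, B1C2CCCC1CCC2 (its boron and bicycle are held in 3 only; 5 keeps one hydrogen of it)
Why: 9-BBN should add to the styrene with boron on the terminal carbon (anti-Markovnikov hydroboration), the B-alkyl Suzuki–Miyaura coupling should then join this sp3 carbon to the aryl bromide while the dioxolane and the unactivated C–F bond stay inert, and base-catalysed methanolysis of the aryl acetate (any acetate lost earlier converges on the same phenol) frees the phenol for step 2.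

**Step 2**
Reactants: 5 4-{2-[5-(1,3-dioxolan-2-yl)-2-fluorophenyl]ethyl}phenol; 6 4-bromo-2-fluorobenzaldehyde
Product: 7 4-bromo-2-(4-{2-[5-(1,3-dioxolan-2-yl)-2-fluorophenyl]ethyl}phenoxy)benzaldehyde
Conditions: 6 (1.1 equiv), K2CO3 (1.5 equiv), DMF, 80 °C
Reagents that add atoms: none
Why: Nucleophilic aromatic substitution (SNAr) in which the phenoxide of 5 should displace the fluoride ortho to the formyl group of 6 through a Meisenheimer intermediate, while the bromide (a far poorer leaving group in SNAr) and the fluorine of 5 (its ring carries only the non-activating acetal) remain.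

**Step 3**
Reactants: 7 4-bromo-2-(4-{2-[5-(1,3-dioxolan-2-yl)-2-fluorophenyl]ethyl}phenoxy)benzaldehyde; 8 1-tert-butoxy-3-ethenylbenzene (3-tert-butoxystyrene)
Product: 10 4-[2-(3-tert-butoxyphenyl)ethyl]-2-(4-{2-[5-(1,3-dioxolan-2-yl)-2-fluorophenyl]ethyl}phenoxy)benzaldehyde, via 9-[2-(3-tert-butoxyphenyl)ethyl]-9-borabicyclo[3.3.1]nonane 9 (not isolated)
Conditions: 8 (1.4 equiv), 9-BBN (1.3 equiv), THF, 0 °C to rt; then K3PO4·H2O (3 equiv), DMF, 10 min; then 7 (1.0 equiv), PdCl2(dppf) (3 mol %), 50 °C
Reagents that add atoms: 9-BBN, B1C2CCCC1CCC2 (its boron and bicycle are held in 9 only; 10 keeps one hydrogen of it)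
Why: Hydroboration/B-alkyl Suzuki–Miyaura coupling as in step 1, here on a bromide activated for oxidative addition by the para-formyl group, with the styrene in excess over 9-BBN and the alkylborane converted to its borate before 7 is added so that no hydride donor should reach the free aldehyde.

**Step 4**
Reactants: 10 4-[2-(3-tert-butoxyphenyl)ethyl]-2-(4-{2-[5-(1,3-dioxolan-2-yl)-2-fluorophenyl]ethyl}phenoxy)benzaldehyde
Product: 11 4-fluoro-3-[2-(4-{2-formyl-5-[2-(3-hydroxyphenyl)ethyl]phenoxy}phenyl)ethyl]benzaldehyde
Conditions: TFA/CH2Cl2 (1:4), H2O (10 equiv), 0 °C to rt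
Reagents that add atoms: water, O
Why: Acidolysis of the aryl tert-butyl ether (the tert-butyl cation leaves as isobutene) and acid-catalysed hydrolysis of the dioxolane should release, in one operation, the ring-D phenol and the ring-A formyl group, that is the nucleophile and the activating group of the ring closure.

**Step 5**
Reactants: 11 4-fluoro-3-[2-(4-{2-formyl-5-[2-(3-hydroxyphenyl)ethyl]phenoxy}phenyl)ethyl]benzaldehyde
Product: 12 macrocyclic dialdehyde (the 18-membered ring of the target with CHO in place of each OH: on ring A para to the ether oxygen, on ring C ortho to the ether oxygen)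
Conditions: Cs2CO3 (3 equiv), DMSO, 90 °C, 11 added by syringe pump over 12 h (final concentration 0.002 M)
Reagents that add atoms: none
Why: Caesium carbonate turns the ring-D phenol into its phenoxide, which adds to the fluorine-bearing carbon of ring A; the negative charge of the Meisenheimer intermediate is delocalised into the para-formyl group, and loss of fluoride gives the diaryl ether (addition–elimination SNAr). The closest known reaction type is the intramolecular SNAr cycloetherification of fluoroarenes carrying an ortho- or para-acceptor (usually nitro) with a tethered phenoxide, a standard entry to 14- to 18-membered macrocyclic diaryl ethers, together with the routine intermolecular SNAr of 4-fluorobenzaldehydes with phenols. One ring is closed, the 18-membered macrocycle, by end-to-end O–C(aryl) bond formation of the open chain (macro-etherification at an sp2 carbon); the four benzene rings are untouched. No stereocentre is formed and the product is achiral. The step needs ring closure to win over chain growth, which slow addition to a dilute, hot suspension of the caesium base should secure, and it needs a single site of attack, which the substrate secures because it holds one phenol and one C–F bond. The aryloxy group ortho to the second formyl group is a far poorer leaving group than fluoride and could only be displaced through a strained nine-membered ring, and the formyl groups, having no α-hydrogen, should not be consumed by the base.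

**Step 6**
Reactants: 12 macrocyclic dialdehyde
Product: 14 CNP0135015.0 (target diphenol), via macrocyclic bis(formate) 13 (not isolated)
Conditions: mCPBA (3 equiv), CH2Cl2, rt; aqueous Na2S2O3/NaHCO3 wash; crude 13 in MeOH, K2CO3 (cat.), rt
Reagents that add atoms: mCPBA, OOC(=O)c1cccc(Cl)c1 (one oxygen inserted per formyl group)
Why: Dakin-type Baeyer–Villiger oxidation in which the aryl group of each Criegee intermediate, made electron-rich by its ortho- or para-aryloxy substituent, should migrate in preference to hydride, so that each formyl group becomes an aryl formate that shields the new phenol from over-oxidation until mild methanolysis releases both hydroxyl groups.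

**Compound list**

1 | 4-ethenylphenyl acetate (4-acetoxystyrene) | CC(=O)Oc1ccc(C=C)cc1 | starting material
2 | 2-(3-bromo-4-fluorophenyl)-1,3-dioxolane | Fc1ccc(cc1Br)C1OCCO1 | starting material
3 | 9-[2-(4-acetoxyphenyl)ethyl]-9-borabicyclo[3.3.1]nonane | CC(=O)Oc1ccc(CCB2C3CCCC2CCC3)cc1 | intermediate
4 | 4-{2-[5-(1,3-dioxolan-2-yl)-2-fluorophenyl]ethyl}phenyl acetate | CC(=O)Oc1ccc(CCc2cc(ccc2F)C2OCCO2)cc1 | intermediate
5 | 4-{2-[5-(1,3-dioxolan-2-yl)-2-fluorophenyl]ethyl}phenol | Oc1ccc(CCc2cc(ccc2F)C2OCCO2)cc1 | intermediate
6 | 4-bromo-2-fluorobenzaldehyde | O=Cc1ccc(Br)cc1F | starting material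
7 | 4-bromo-2-(4-{2-[5-(1,3-dioxolan-2-yl)-2-fluorophenyl]ethyl}phenoxy)benzaldehyde | O=Cc1ccc(Br)cc1Oc1ccc(CCc2cc(ccc2F)C2OCCO2)cc1 | intermediate
8 | 1-tert-butoxy-3-ethenylbenzene (3-tert-butoxystyrene) | CC(C)(C)Oc1cccc(C=C)c1 | starting material
9 | 9-[2-(3-tert-butoxyphenyl)ethyl]-9-borabicyclo[3.3.1]nonane | CC(C)(C)Oc1cccc(CCB2C3CCCC2CCC3)c1 | intermediate
10 | 4-[2-(3-tert-butoxyphenyl)ethyl]-2-(4-{2-[5-(1,3-dioxolan-2-yl)-2-fluorophenyl]ethyl}phenoxy)benzaldehyde | O=Cc1ccc(CCc2cccc(OC(C)(C)C)c2)cc1Oc1ccc(CCc2cc(ccc2F)C2OCCO2)cc1 | intermediate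
11 | 4-fluoro-3-[2-(4-{2-formyl-5-[2-(3-hydroxyphenyl)ethyl]phenoxy}phenyl)ethyl]benzaldehyde | O=Cc1ccc(CCc2cccc(O)c2)cc1Oc1ccc(CCc2cc(C=O)ccc2F)cc1 | intermediate
12 | macrocyclic dialdehyde (target ring with CHO in place of each OH) | O=Cc1ccc2c(c1)CCc1ccc(cc1)Oc1cc(ccc1C=O)CCc1cccc(c1)O2 | intermediate
13 | macrocyclic bis(formate) (target with OCHO in place of each OH) | O=COc1ccc2c(c1)CCc1ccc(cc1)Oc1cc(ccc1OC=O)CCc1cccc(c1)O2 | intermediate
14 | CNP0135015.0, macrocyclic bis(bibenzyl) bis-ether diphenol | Oc1ccc2c(c1)CCc1ccc(cc1)Oc1cc(ccc1O)CCc1cccc(c1)O2 | target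

**Total step count:** 6
**Longest linear sequence:** 6 (1/2 → 5 → 7 → 10 → 11 → 12 → 14)

**Steps most likely to fail**

1. Step 5. Chain growth by intermolecular etherification may outrun ring closure, because the attacked carbon is flanked by the CH2CH2 chain and activated only by a formyl group. The fallback makes this hindered ether intermolecularly and closes the same macrocycle at a C–C bond instead. It sets out from 7. Aqueous HCl in THF hydrolyses the dioxolane to 4-bromo-2-{4-[2-(2-fluoro-5-formylphenyl)ethyl]phenoxy}benzaldehyde F1. SNAr with commercial 3-ethenylphenol in excess (K2CO3, DMSO, 100 °C, no dilution needed) should give 4-bromo-2-(4-{2-[2-(3-ethenylphenoxy)-5-formylphenyl]ethyl}phenoxy)benzaldehyde F2. An intramolecular Mizoroki–Heck reaction (Pd(OAc)2, P(o-tol)3, K2CO3, DMF, 100 °C, high dilution) should close the 18-membered ring as the macrocyclic (E)-stilbene dialdehyde F3. Hydrogenation of the C=C bond with a catalyst that spares aryl aldehydes (H2, Pd/C poisoned with Ph2S, EtOAc) should give 12, where the route is rejoined.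

2. Step 3. Hydride transfer from the alkylborane (or from residual B–H) to the free formyl group, or protodeboronation, may erode the coupling. The fallback avoids boron and sets out from 7 and 8. A Mizoroki–Heck reaction (Pd(OAc)2, P(o-tol)3, K2CO3, DMF, 100 °C) should give 2-(4-{2-[5-(1,3-dioxolan-2-yl)-2-fluorophenyl]ethyl}phenoxy)-4-[(E)-2-(3-tert-butoxyphenyl)ethenyl]benzaldehyde F4. Chemoselective hydrogenation of the stilbene (H2, Pd/C poisoned with Ph2S, EtOAc) should give 10, where the route is rejoined.

3. Step 6. Hydride instead of aryl migration at the less electron-rich formyl group (ring A) may give carboxylic acid, or the freed phenols may be oxidised further. The fallback drives both formyl groups to the acid on purpose and removes the carboxyl carbon by a radical route. It sets out from 12. Pinnick oxidation (NaClO2, NaH2PO4, 2-methyl-2-butene, t-BuOH/H2O) should give the macrocyclic dicarboxylic acid F5. Photochemical copper-mediated decarboxylative C–O coupling (Cu(OTf)2, copper(I) thiophene-2-carboxylate, MeCN, 365 nm, 35 °C) should give the macrocyclic bis(thiophene-2-carboxylate) F6. Hydrolysis (LiOH, THF/H2O) should give 14, the target.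

**Further compounds**

F1 | step 5 | 4-bromo-2-{4-[2-(2-fluoro-5-formylphenyl)ethyl]phenoxy}benzaldehyde | O=Cc1ccc(Br)cc1Oc1ccc(CCc2cc(C=O)ccc2F)cc1
F2 | step 5 | 4-bromo-2-(4-{2-[2-(3-ethenylphenoxy)-5-formylphenyl]ethyl}phenoxy)benzaldehyde | O=Cc1ccc(Br)cc1Oc1ccc(CCc2cc(C=O)ccc2Oc2cccc(C=C)c2)cc1
F3 | step 5 | macrocyclic (E)-stilbene dialdehyde (12 with CH=CH between rings C and D) | O=Cc1ccc2c(c1)CCc1ccc(cc1)Oc1cc(ccc1C=O)/C=C/c1cccc(c1)O2
F4 | step 3 | 2-(4-{2-[5-(1,3-dioxolan-2-yl)-2-fluorophenyl]ethyl}phenoxy)-4-[(E)-2-(3-tert-butoxyphenyl)ethenyl]benzaldehyde | O=Cc1ccc(/C=C/c2cccc(OC(C)(C)C)c2)cc1Oc1ccc(CCc2cc(ccc2F)C2OCCO2)cc1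
F5 | step 6 | macrocyclic dicarboxylic acid (12 with CO2H in place of each CHO) | OC(=O)c1ccc2c(c1)CCc1ccc(cc1)Oc1cc(ccc1C(O)=O)CCc1cccc(c1)O2
F6 | step 6 | macrocyclic bis(thiophene-2-carboxylate) of the target | O=C(Oc1ccc2c(c1)CCc1ccc(cc1)Oc1cc(ccc1OC(=O)c1cccs1)CCc1cccc(c1)O2)c1cccs1
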